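**Plan**

1. Retrosynthesis cuts the ketone arm first, at the bond between its α-carbon and the carbonyl carbon (aldol of a ring B arylacetyl imide with a vanillin unit, then oxidation). It then cuts the dihydrobenzofuran at C2–C3 (carbene insertion into a benzyl ether C–H), the furofuran at both benzylic C–O bonds (C2–O3, C6–O7), and last the chain at C5–C6 and C1–C2.
2. The enabling feature: furofuran bridgeheads C1 and C5 each carry one CH2–O carbon (C8, C4) and one benzylic carbon (C2, C6). That is the pattern of a trans-3,4-disubstituted γ-alkoxybutyrolactone with C8 as carbonyl and C4 as acetal carbon, so a ring C dithiane anion, a menthyloxybutenolide and a ring B aldehyde give the C6–C5–C1–C2 chain in one operation.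
3. Forward: chain assembly (no ring closed), then both tetrahydrofuran rings of the furofuran in one acid step, then the dihydrofuran ring on ring C, then the ketone arm on ring B, then desilylation.
4. Stereochemistry: C1 and C5 come from the (−)-menthol-derived acetal centre; C2 and C6 from trans-selective cationic ring closure; the cis dihydrobenzofuran centres from a chiral dirhodium catalyst; the ketone α-carbon from (R)-4-benzyloxazolidinone.

Key step: step 10

Labels: the furofuran is numbered as 3,7-dioxabicyclo[3.3.0]octane (C2 carries ring B, C6 carries ring C); ring D is the aryl of the ketone, ring E the 2-aryl group of the dihydrobenzofuran; TIPS = triisopropylsilyl, TIPSO = triisopropylsilyloxy, TBS = tert-butyldimethylsilyl.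
Assumption 1: the dihydrobenzofuran of the target is read as cis-(2S,3S); the (R)-configured phthaloyl-tert-leucinate dirhodium catalyst is taken to give the matching (2S,3R) ester 24 by analogy with simpler 2-(benzyloxy)aryl diazoacetates, and its mirror image would be used if the sense proved opposite.
Assumption 2: the benzylic carbinol carbons of 16, 17 and 18 are expected as epimer mixtures and are written without configuration, because both are re-formed in step 13.

**Route**

Step 1
Reactants: 1 furfural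
Product: 2 5-hydroxyfuran-2(5H)-one
Conditions: O2, methylene blue (cat.), MeOH, visible light, rt
Reagents that add atoms: oxygen, O=O
Why: Dye-sensitised photooxygenation, in which singlet oxygen adds [4+2] across the furan and methanolysis of the endoperoxide at the formyl carbon expels methyl formate to leave the racemic hydroxybutenolide.

Step 2
Reactants: 2 5-hydroxyfuran-2(5H)-one; 3 (−)-menthol
Product: 4 (5R)-5-menthyloxyfuran-2(5H)-one
Conditions: CSA (cat.), toluene, reflux, Dean–Stark; crystallisation from petroleum ether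
Reagents that add atoms: none
Why: Acid-catalysed acetalisation of the pseudo-acid gives both C5 epimers, which interconvert under the acid while the (5R)-epimer crystallises, so the acetal centre is set by crystallisation-driven epimerisation with (−)-menthol as the source of chirality.

Step 3
Reactants: 5 vanillin
Product: 6 3-methoxy-4-(triisopropylsilyloxy)benzaldehyde
Conditions: TIPSCl, imidazole, DMF, rt
Reagents that add atoms: triisopropylsilyl chloride, CC(C)[Si](Cl)(C(C)C)C(C)C
Why: Imidazole-promoted silyl ether formation on the phenol gives a bulky aryl silyl ether that should survive the later organolithium, hydride and mildly acidic steps.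

Step 4
Reactants: 6 3-methoxy-4-(triisopropylsilyloxy)benzaldehyde
Product: 7 [3-methoxy-4-(triisopropylsilyloxy)phenyl]methanol
Conditions: NaBH4, MeOH, 0 °C
Reagents that add atoms: none
Why: Borohydride reduction of the aryl aldehyde to the benzylic alcohol, with no stereocentre formed.

Step 5
Reactants: 5 vanillin
Product: 8 4-(allyloxy)-3-methoxybenzaldehyde
Conditions: allyl bromide, K2CO3, acetone, reflux
Reagents that add atoms: allyl bromide, C=CCBr
Why: Williamson etherification of the phenoxide with allyl bromide.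

Step 6
Reactants: 8 4-(allyloxy)-3-methoxybenzaldehyde
Product: 9 3-allyl-4-hydroxy-5-methoxybenzaldehyde
Conditions: N,N-diethylaniline, 200 °C
Reagents that add atoms: none
Why: Aromatic Claisen rearrangement ([3,3]-sigmatropic shift, then tautomerisation) delivers the allyl group to the only free ortho position.

Step 7
Reactants: 9 3-allyl-4-hydroxy-5-methoxybenzaldehyde
Product: 10 2-allyl-4-(1,3-dithian-2-yl)-6-methoxyphenol
Conditions: propane-1,3-dithiol, BF3·OEt2 (cat.), CH2Cl2, 0 °C to rt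
Reagents that add atoms: propane-1,3-dithiol, SCCCS
Why: Lewis acid-catalysed dithioacetalisation masks the aldehyde as the acyl anion precursor while the phenol and the alkene stay inert.

Step 8
Reactants: 10 2-allyl-4-(1,3-dithian-2-yl)-6-methoxyphenol; 7 [3-methoxy-4-(triisopropylsilyloxy)phenyl]methanol
Product: 11 ring C dithiane bearing the ring E benzyl ether
Conditions: PPh3, DIAD, THF, 0 °C to rt
Reagents that add atoms: none
Why: Mitsunobu etherification of the phenol with the primary benzylic alcohol installs the ring E benzyl ether whose methylene later supplies the C–H bond for carbene insertion.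

Step 9
Reactants: 12 5-bromovanillin
Product: 13 3-bromo-5-methoxy-4-(triisopropylsilyloxy)benzaldehyde
Conditions: TIPSOTf, 2,6-lutidine, CH2Cl2, 0 °C
Reagents that add atoms: triisopropylsilyl trifluoromethanesulfonate, CC(C)[Si](OS(=O)(=O)C(F)(F)F)(C(C)C)C(C)C
Why: Silyl triflate silylation of the hindered ortho-bromophenol.

Step 10
Reactants: 11 ring C dithiane; 4 (5R)-5-menthyloxyfuran-2(5H)-one; 13 3-bromo-5-methoxy-4-(triisopropylsilyloxy)benzaldehyde
Product: 16 trans-3,4-disubstituted 5-menthyloxy lactone aldol adduct, via lithiated dithiane 14 (not isolated), via lithium lactone enolate 15 (not isolated)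
Conditions: n-BuLi, THF, −78 to −30 °C; 4, −78 °C; 13, −78 °C; AcOH quench
Reagents that add atoms: none
Why: n-BuLi removes the dithiane C–H of 11 to give the sulfur-stabilised benzylic anion 14, which adds 1,4 to butenolide 4 to form the C6–C5 bond and the lithium enolate 15, and 15 then adds to aldehyde 13 to form the C1–C2 bond; the closest known reaction type is the tandem conjugate addition–aldol of lithiated dithioacetals with 5-alkoxyfuran-2(5H)-ones used for lignan lactones. No ring is closed: three components are joined and three stereocentres arise. C5 (lactone C4, R) is controlled by the acetal centre, the bulky nucleophile entering anti to the menthyloxy group, and C1 (lactone C3, S) is controlled by the new C4 substituent, the aldehyde approaching the enolate face opposite to it to give the trans-3,4 lactone. The C2 carbinol is not reliably controlled and is carried as an epimer mixture because it is re-formed in step 13. The step needs 1,4- rather than 1,2-addition, which the soft and hindered 2-aryl dithianyl anion should secure, and facial selectivity, which the single stereocentre of 4 next to the β-carbon should secure. The aryl bromide of 13 is safe because it meets only the enolate, the alkyllithium having been consumed before 13 is added.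

Step 11
Reactants: 16 lactone aldol adduct
Product: 17 keto lactone
Conditions: MeI, CaCO3, MeCN/H2O (9:1), 45 °C
Reagents that add atoms: water, O
Why: Alkylative dithiane hydrolysis (S-methylation, opening to the aryl-stabilised thionium ion, hydration) is chosen over thiophilic mercury salts because MeI leaves the allyl group and the aryl bromide alone, and the buffered medium should not disturb the trans lactone centres.

Step 12
Reactants: 17 keto lactone
Product: 18 tetraol
Conditions: LiAlH4, THF, 0 °C to rt; H2O, aq. NaOH work-up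
Reagents that add atoms: none
Why: Hydride reduction of ketone, lactone and acetal in one operation: the lactone opens to a hemiacetal that loses menthoxide and is reduced further, so C8 and C4 become CH2OH while C1 and C5 keep their configuration, and the new C6 carbinol forms unselectively, which does not matter.

Step 13
Reactants: 18 tetraol
Product: 19 furofuran core
Conditions: CSA (10 mol %), CH2Cl2, 0 °C; Et3N quench
Reagents that add atoms: none
Why: Acid-catalysed double dehydrative etherification (SN1): each benzylic carbinol ionises to a para-oxygen-stabilised cation that is captured 5-exo by the primary hydroxyl of the far bridgehead (C4–OH on C2, C8–OH on C6), each aryl group taking the exo position trans to the neighbouring ring carbon, so C2 and C6 are both set as S under kinetic control by the fixed bridgeheads whatever the carbinol configuration.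

Step 14
Reactants: 19 furofuran core
Product: 21 ring C arylacetic acid, via arylacetaldehyde 20 (not isolated)
Conditions: OsO4 (cat.), NaIO4, 2,6-lutidine, dioxane/H2O, rt; then NaClO2, NaH2PO4, 2-methyl-2-butene, t-BuOH/H2O, 0 °C to rt
Reagents that add atoms: sodium periodate, [Na+].[O-]I(=O)(=O)=O; sodium chlorite, [Na+].[O-]Cl=O
Why: Lemieux–Johnson cleavage of the terminal alkene followed by Pinnick oxidation of the crude arylacetaldehyde, both near neutral so that silyl ethers, benzylic ethers and the aryl bromide should survive.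

Step 15
Reactants: 21 ring C arylacetic acid
Product: 22 methyl arylacetate
Conditions: TMSCHN2, toluene/MeOH, 0 °C
Reagents that add atoms: (trimethylsilyl)diazomethane, C[Si](C)(C)C=[N+]=[N-]
Why: Methyl esterification with the diazoalkane under neutral conditions.

Step 16
Reactants: 22 methyl arylacetate
Product: 23 methyl aryldiazoacetate
Conditions: 4-acetamidobenzenesulfonyl azide, DBU, MeCN, 0 °C to rt
Reagents that add atoms: 4-acetamidobenzenesulfonyl azide, CC(=O)Nc1ccc(cc1)S(=O)(=O)N=[N+]=[N-]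
Why: Regitz diazo transfer to the arylacetate gives the donor/acceptor diazo ester.

Step 17
Reactants: 23 methyl aryldiazoacetate
Product: 24 cis-dihydrobenzofuran ester
Conditions: Rh2(R-PTTL)4, i.e. dirhodium tetrakis[N-phthaloyl-(R)-tert-leucinate] (1 mol %), toluene, −60 °C
Reagents that add atoms: none
Why: Dirhodium carbenoid 1,5-C–H insertion into the ring E benzyl ether methylene closes the dihydrofuran ring, the chiral carboxylate ligands selecting the enantiotopic C–H bond and the cis arrangement, so that the kinetic cis-(2S,3R) ester should result (carbene carbon becomes C3, benzylic carbon C2).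

Step 18
Reactants: 24 cis-dihydrobenzofuran ester
Product: 25 ring B allyl compound
Conditions: allylSnBu3, Pd(PPh3)4 (5 mol %), toluene, 100 °C
Reagents that add atoms: allyltributylstannane, C=CC[Sn](CCCC)(CCCC)CCCC
Why: Stille cross-coupling (oxidative addition of zerovalent palladium to the aryl bromide, allyl transfer from tin, reductive elimination) runs without base and so should not epimerise the cis ester.

Step 19
Reactants: 25 ring B allyl compound
Product: 27 ring B arylacetic acid, via arylacetaldehyde 26 (not isolated)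
Conditions: OsO4 (cat.), NaIO4, 2,6-lutidine, dioxane/H2O, rt; then NaClO2, NaH2PO4, 2-methyl-2-butene, t-BuOH/H2O, 0 °C to rt
Reagents that add atoms: sodium periodate, [Na+].[O-]I(=O)(=O)=O; sodium chlorite, [Na+].[O-]Cl=O
Why: Lemieux–Johnson cleavage and Pinnick oxidation as in step 14, now on the only alkene left.

Step 20
Reactants: 27 ring B arylacetic acid; 28 (R)-4-benzyl-1,3-oxazolidin-2-one
Product: 30 N-arylacetyl oxazolidinone, via mixed pivalic anhydride 29 (not isolated)
Conditions: PivCl, Et3N, THF, −20 °C; then 28, LiCl, −20 °C to rt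
Reagents that add atoms: none
Why: Mixed-anhydride N-acylation of the oxazolidinone in its LiCl/Et3N form attaches the chiral auxiliary without strong base, which protects the cis ester.

Step 21
Reactants: 30 N-arylacetyl oxazolidinone; 6 3-methoxy-4-(triisopropylsilyloxy)benzaldehyde
Product: 32 syn-aldol adduct, via boron enolate 31 (not isolated)
Conditions: Bu2BOTf (1.1 equiv), i-Pr2NEt, CH2Cl2, −78 to 0 °C; 6, −78 to 0 °C; H2O2, MeOH, pH 7 buffer (NaH2PO4/Na2HPO4)
Reagents that add atoms: none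
Why: Evans syn-aldol, in which the Z boron enolate reacts through a Zimmerman–Traxler chair on the face opposite the auxiliary benzyl group, fixing the α-carbon (R in the imide, S in the target after the change of priorities) and a carbinol carbon that is oxidised later, while the near-stoichiometric boron triflate should leave the methyl ester unenolised.

Step 22
Reactants: 32 syn-aldol adduct
Product: 33 triol
Conditions: LiBH4, MeOH (2 equiv), THF, 0 °C to rt
Reagents that add atoms: none
Why: Hydride reduction in which LiBH4 cleaves the imide to the primary alcohol with release of the auxiliary and also reduces the methyl ester to the C3 hydroxymethyl group, leaving all stereocentres untouched.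

Step 23
Reactants: 33 triol
Product: 34 tris-silylated hydroxy ketone
Conditions: MnO2 (activated, excess), CH2Cl2, rt
Reagents that add atoms: none
Why: Chemoselective MnO2 oxidation of the electron-rich benzylic secondary alcohol in the presence of two non-benzylic primary alcohols, under neutral heterogeneous conditions that should leave the adjacent α-aryl stereocentre intact.

Step 24
Reactants: 34 tris-silylated hydroxy ketone
Product: 35 CNP0174045.1
Conditions: TBAF, AcOH (1:1), THF, 0 °C
Reagents that add atoms: none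
Why: Fluoride desilylation of the three aryl silyl ethers, buffered with acetic acid so that the β-hydroxy ketone should neither epimerise nor undergo retro-aldol cleavage.

**Compound list**

1 | furfural | O=Cc1ccco1 | starting material
2 | 5-hydroxyfuran-2(5H)-one (racemic) | O=C1C=CC(O)O1 | intermediate
3 | (−)-menthol, (1R,2S,5R)-2-isopropyl-5-methylcyclohexan-1-ol | CC(C)[C@@H]1CC[C@@H](C)C[C@H]1O | starting material
4 | (5R)-5-[(1R,2S,5R)-menthyloxy]furan-2(5H)-one | CC(C)[C@@H]1CC[C@@H](C)C[C@H]1O[C@H]1C=CC(=O)O1 | intermediate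
5 | vanillin | O=Cc1ccc(O)c(OC)c1 | starting material
6 | 3-methoxy-4-(triisopropylsilyloxy)benzaldehyde | O=Cc1ccc(O[Si](C(C)C)(C(C)C)C(C)C)c(OC)c1 | intermediate
7 | [3-methoxy-4-(triisopropylsilyloxy)phenyl]methanol | OCc1ccc(O[Si](C(C)C)(C(C)C)C(C)C)c(OC)c1 | intermediate
8 | 4-(allyloxy)-3-methoxybenzaldehyde | C=CCOc1ccc(C=O)cc1OC | intermediate
9 | 3-allyl-4-hydroxy-5-methoxybenzaldehyde | C=CCc1cc(C=O)cc(OC)c1O | intermediate
10 | 2-allyl-4-(1,3-dithian-2-yl)-6-methoxyphenol | C=CCc1cc(C2SCCCS2)cc(OC)c1O | intermediate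
11 | 2-(3-allyl-5-methoxy-4-{[3-methoxy-4-(triisopropylsilyloxy)benzyl]oxy}phenyl)-1,3-dithiane | C=CCc1cc(C2SCCCS2)cc(OC)c1OCc1ccc(O[Si](C(C)C)(C(C)C)C(C)C)c(OC)c1 | intermediate
12 | 5-bromovanillin (3-bromo-4-hydroxy-5-methoxybenzaldehyde) | O=Cc1cc(Br)c(O)c(OC)c1 | starting material
13 | 3-bromo-5-methoxy-4-(triisopropylsilyloxy)benzaldehyde | O=Cc1cc(Br)c(O[Si](C(C)C)(C(C)C)C(C)C)c(OC)c1 | intermediate
14 | 2-lithio derivative of dithiane 11 | [Li]C1(c2cc(CC=C)c(OCc3ccc(O[Si](C(C)C)(C(C)C)C(C)C)c(OC)c3)c(OC)c2)SCCCS1 | intermediate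
15 | lithium enolate of the (4R,5R)-4-(2-aryl-1,3-dithian-2-yl)-5-menthyloxy lactone | CC(C)[C@@H]1CC[C@@H](C)C[C@H]1O[C@H]1[C@H](C2(c3cc(CC=C)c(OCc4ccc(O[Si](C(C)C)(C(C)C)C(C)C)c(OC)c4)c(OC)c3)SCCCS2)C=C(O[Li])O1 | intermediate
16 | (3S,4R,5R)-3-{[3-bromo-5-methoxy-4-(TIPSO)phenyl](hydroxy)methyl}-4-[2-(3-allyl-5-methoxy-4-{[3-methoxy-4-(TIPSO)benzyl]oxy}phenyl)-1,3-dithian-2-yl]-5-[(1R,2S,5R)-menthyloxy]dihydrofuran-2(3H)-one, carbinol epimers | CC(C)[C@@H]1CC[C@@H](C)C[C@H]1O[C@H]1[C@H](C2(c3cc(CC=C)c(OCc4ccc(O[Si](C(C)C)(C(C)C)C(C)C)c(OC)c4)c(OC)c3)SCCCS2)[C@@H](C(O)c2cc(Br)c(O[Si](C(C)C)(C(C)C)C(C)C)c(OC)c2)C(=O)O1 | intermediate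
17 | (3S,4R,5R)-4-(3-allyl-5-methoxy-4-{[3-methoxy-4-(TIPSO)benzyl]oxy}benzoyl)-3-{[3-bromo-5-methoxy-4-(TIPSO)phenyl](hydroxy)methyl}-5-[(1R,2S,5R)-menthyloxy]dihydrofuran-2(3H)-one, carbinol epimers | CC(C)[C@@H]1CC[C@@H](C)C[C@H]1O[C@H]1[C@H](C(=O)c2cc(CC=C)c(OCc3ccc(O[Si](C(C)C)(C(C)C)C(C)C)c(OC)c3)c(OC)c2)[C@@H](C(O)c2cc(Br)c(O[Si](C(C)C)(C(C)C)C(C)C)c(OC)c2)C(=O)O1 | intermediate
18 | (2R,3R)-1-[3-bromo-5-methoxy-4-(TIPSO)phenyl]-4-(3-allyl-5-methoxy-4-{[3-methoxy-4-(TIPSO)benzyl]oxy}phenyl)-2,3-bis(hydroxymethyl)butane-1,4-diol, epimers at C1 and C4 | OC[C@H](C(O)c1cc(CC=C)c(OCc2ccc(O[Si](C(C)C)(C(C)C)C(C)C)c(OC)c2)c(OC)c1)[C@@H](C(O)c1cc(Br)c(O[Si](C(C)C)(C(C)C)C(C)C)c(OC)c1)CO | intermediate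
19 | (1R,2S,5R,6S)-2-[3-bromo-5-methoxy-4-(TIPSO)phenyl]-6-(3-allyl-5-methoxy-4-{[3-methoxy-4-(TIPSO)benzyl]oxy}phenyl)-3,7-dioxabicyclo[3.3.0]octane | COc1cc([C@H]2OC[C@H]3[C@@H]2CO[C@@H]3c2cc(CC=C)c(OCc3ccc(O[Si](C(C)C)(C(C)C)C(C)C)c(OC)c3)c(OC)c2)cc(Br)c1O[Si](C(C)C)(C(C)C)C(C)C | intermediate
20 | as 19 with the allyl group cut to CH2CHO (ring C arylacetaldehyde) | COc1cc([C@H]2OC[C@H]3[C@@H]2CO[C@@H]3c2cc(CC=O)c(OCc3ccc(O[Si](C(C)C)(C(C)C)C(C)C)c(OC)c3)c(OC)c2)cc(Br)c1O[Si](C(C)C)(C(C)C)C(C)C | intermediate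
21 | as 19 with the allyl group replaced by CH2CO2H (ring C arylacetic acid) | COc1cc([C@H]2OC[C@H]3[C@@H]2CO[C@@H]3c2cc(CC(=O)O)c(OCc3ccc(O[Si](C(C)C)(C(C)C)C(C)C)c(OC)c3)c(OC)c2)cc(Br)c1O[Si](C(C)C)(C(C)C)C(C)C | intermediate
22 | methyl ester of 21 | COc1cc([C@H]2OC[C@H]3[C@@H]2CO[C@@H]3c2cc(CC(=O)OC)c(OCc3ccc(O[Si](C(C)C)(C(C)C)C(C)C)c(OC)c3)c(OC)c2)cc(Br)c1O[Si](C(C)C)(C(C)C)C(C)C | intermediate
23 | α-diazo derivative of ester 22 | COc1cc([C@H]2OC[C@H]3[C@@H]2CO[C@@H]3c2cc(C(=[N+]=[N-])C(=O)OC)c(OCc3ccc(O[Si](C(C)C)(C(C)C)C(C)C)c(OC)c3)c(OC)c2)cc(Br)c1O[Si](C(C)C)(C(C)C)C(C)C | intermediate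
24 | methyl (2S,3R)-5-{(1R,2S,5R,6S)-6-[3-bromo-5-methoxy-4-(TIPSO)phenyl]-3,7-dioxabicyclo[3.3.0]octan-2-yl}-7-methoxy-2-[3-methoxy-4-(TIPSO)phenyl]-2,3-dihydro-1-benzofuran-3-carboxylate (cis) | COc1cc([C@H]2OC[C@H]3[C@@H]2CO[C@@H]3c2cc(OC)c3c(c2)[C@@H](C(=O)OC)[C@@H](c2ccc(O[Si](C(C)C)(C(C)C)C(C)C)c(OC)c2)O3)cc(Br)c1O[Si](C(C)C)(C(C)C)C(C)C | intermediate
25 | as 24 with Br replaced by allyl | COc1cc([C@H]2OC[C@H]3[C@@H]2CO[C@@H]3c2cc(OC)c3c(c2)[C@@H](C(=O)OC)[C@@H](c2ccc(O[Si](C(C)C)(C(C)C)C(C)C)c(OC)c2)O3)cc(CC=C)c1O[Si](C(C)C)(C(C)C)C(C)C | intermediate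
26 | as 24 with Br replaced by CH2CHO (ring B arylacetaldehyde) | COc1cc([C@H]2OC[C@H]3[C@@H]2CO[C@@H]3c2cc(OC)c3c(c2)[C@@H](C(=O)OC)[C@@H](c2ccc(O[Si](C(C)C)(C(C)C)C(C)C)c(OC)c2)O3)cc(CC=O)c1O[Si](C(C)C)(C(C)C)C(C)C | intermediate
27 | as 24 with Br replaced by CH2CO2H (ring B arylacetic acid) | COc1cc([C@H]2OC[C@H]3[C@@H]2CO[C@@H]3c2cc(OC)c3c(c2)[C@@H](C(=O)OC)[C@@H](c2ccc(O[Si](C(C)C)(C(C)C)C(C)C)c(OC)c2)O3)cc(CC(=O)O)c1O[Si](C(C)C)(C(C)C)C(C)C | intermediate
28 | (R)-4-benzyl-1,3-oxazolidin-2-one | O=C1N[C@H](Cc2ccccc2)CO1 | starting material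
29 | mixed anhydride of acid 27 with pivalic acid | COc1cc([C@H]2OC[C@H]3[C@@H]2CO[C@@H]3c2cc(OC)c3c(c2)[C@@H](C(=O)OC)[C@@H](c2ccc(O[Si](C(C)C)(C(C)C)C(C)C)c(OC)c2)O3)cc(CC(=O)OC(=O)C(C)(C)C)c1O[Si](C(C)C)(C(C)C)C(C)C | intermediate
30 | (R)-4-benzyl-3-(arylacetyl)oxazolidin-2-one derived from acid 27 | COc1cc([C@H]2OC[C@H]3[C@@H]2CO[C@@H]3c2cc(OC)c3c(c2)[C@@H](C(=O)OC)[C@@H](c2ccc(O[Si](C(C)C)(C(C)C)C(C)C)c(OC)c2)O3)cc(CC(=O)N2[C@H](Cc3ccccc3)COC2=O)c1O[Si](C(C)C)(C(C)C)C(C)C | intermediate
31 | Z dibutylboron enolate of imide 30 | COc1cc([C@H]2OC[C@H]3[C@@H]2CO[C@@H]3c2cc(OC)c3c(c2)[C@@H](C(=O)OC)[C@@H](c2ccc(O[Si](C(C)C)(C(C)C)C(C)C)c(OC)c2)O3)cc(/C=C(\OB(CCCC)CCCC)N2[C@H](Cc3ccccc3)COC2=O)c1O[Si](C(C)C)(C(C)C)C(C)C | intermediate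
32 | (2R,3R)-syn aldol adduct: imide 30 carrying at its α-carbon the (R)-hydroxy[3-methoxy-4-(TIPSO)phenyl]methyl group | COc1cc([C@H]2OC[C@H]3[C@@H]2CO[C@@H]3c2cc(OC)c3c(c2)[C@@H](C(=O)OC)[C@@H](c2ccc(O[Si](C(C)C)(C(C)C)C(C)C)c(OC)c2)O3)cc([C@@H](C(=O)N2[C@H](Cc3ccccc3)COC2=O)[C@@H](O)c2ccc(O[Si](C(C)C)(C(C)C)C(C)C)c(OC)c2)c1O[Si](C(C)C)(C(C)C)C(C)C | intermediate
33 | triol: ring B side chain (1R,2S)-1-[3-methoxy-4-(TIPSO)phenyl]propane-1,3-diol-2-yl, dihydrobenzofuran (2S,3S)-3-hydroxymethyl, furofuran (1R,2S,5R,6S) | COc1cc([C@H]2OC[C@H]3[C@@H]2CO[C@@H]3c2cc(OC)c3c(c2)[C@@H](CO)[C@@H](c2ccc(O[Si](C(C)C)(C(C)C)C(C)C)c(OC)c2)O3)cc([C@@H](CO)[C@@H](O)c2ccc(O[Si](C(C)C)(C(C)C)C(C)C)c(OC)c2)c1O[Si](C(C)C)(C(C)C)C(C)C | intermediate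
34 | tris(triisopropylsilyl) ether of the target at the three phenols (ketone α-carbon S) | COc1cc([C@H]2OC[C@H]3[C@@H]2CO[C@@H]3c2cc(OC)c3c(c2)[C@@H](CO)[C@@H](c2ccc(O[Si](C(C)C)(C(C)C)C(C)C)c(OC)c2)O3)cc([C@@H](CO)C(=O)c2ccc(O[Si](C(C)C)(C(C)C)C(C)C)c(OC)c2)c1O[Si](C(C)C)(C(C)C)C(C)C | intermediate
35 | CNP0174045.1 | COc1cc(C(=O)[C@H](CO)c2cc([C@H]3OC[C@H]4[C@@H]3CO[C@@H]4c3cc(OC)c4c(c3)[C@@H](CO)[C@@H](c3ccc(O)c(OC)c3)O4)cc(OC)c2O)ccc1O | target

**Totals**

Total step count: 24.
Longest linear sequence: 19 steps (vanillin through steps 5, 6, 7, 8, then 10 to 24).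

**Steps most likely to fail**

Step 13. Under the acid that ionises the carbinols, the new benzylic ethers can re-ionise, so the aryl groups may drift from exo to endo; the ring C cation may also be trapped by the other benzylic hydroxyl to give a 2,5-diaryl tetrahydrofuran. The fallback fixes both benzylic centres by reagent control and closes the rings at the primary carbons instead. It sets out from 18. TBSCl and imidazole silylate the two primary hydroxyls to give the bis-silyl ether F1. Dess–Martin periodinane with NaHCO3 oxidises both benzylic carbinols to the diketone F2. Corey–Bakshi–Shibata reduction with (R)-2-methyl-CBS-oxazaborolidine and BH3·SMe2 gives the (S,S)-diol F3. HF·pyridine removes the primary silyl ethers to give the configurationally defined tetraol F4. MsCl in pyridine then mesylates the primary hydroxyls, which are displaced in situ by the benzylic hydroxyls with retention at C2 and C6, and the sequence comes back to the route at 19.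

Step 23. Oxidation at the hindered carbinol next to the ortho-silyloxy aryl group may be slow, which leaves time for epimerisation at the new α-aryl ketone carbon, retro-aldol loss of formaldehyde, or attack on the primary alcohols. The fallback replaces oxidant selectivity by protecting-group differentiation. It sets out from 33. TBSCl and imidazole silylate the two primary hydroxyls to give the bis-silyl ether F5. Dess–Martin periodinane with NaHCO3 oxidises the remaining secondary alcohol to the ketone F6. HF·pyridine followed by TBAF/AcOH removes the two alkyl and three aryl silyl groups, and the sequence comes back to the route at 35.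

Step 11. S-Alkylation of the hindered dithiane may be slow, and the exposed keto lactone can meanwhile epimerise next to the ketone or lose the lactone carboxylate by β-elimination. The fallback changes the order of oxidation states so that no keto lactone is formed. It sets out from 16. LiAlH4 reduces the lactone and the acetal first to give the triol dithiane F7. MeI and CaCO3 in aqueous MeCN then unmask the ketone, which is captured at once by the C8 hydroxyl as the cyclic hemiketal F8. NaBH4 reduces F8 through its open hydroxy ketone form, and the sequence comes back to the route at 18.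

**Further compounds**

F1 | step 13 | bis(tert-butyldimethylsilyl) ether of tetraol 18 at both primary hydroxyls, carbinol epimers | CC(C)(C)[Si](C)(C)OC[C@H](C(O)c1cc(CC=C)c(OCc2ccc(O[Si](C(C)C)(C(C)C)C(C)C)c(OC)c2)c(OC)c1)[C@@H](C(O)c1cc(Br)c(O[Si](C(C)C)(C(C)C)C(C)C)c(OC)c1)CO[Si](C)(C)C(C)(C)C
F2 | step 13 | (2R,3R)-1,4-diaryl-2,3-bis(tert-butyldimethylsilyloxymethyl)butane-1,4-dione | CC(C)(C)[Si](C)(C)OC[C@H](C(=O)c1cc(CC=C)c(OCc2ccc(O[Si](C(C)C)(C(C)C)C(C)C)c(OC)c2)c(OC)c1)[C@@H](C(=O)c1cc(Br)c(O[Si](C(C)C)(C(C)C)C(C)C)c(OC)c1)CO[Si](C)(C)C(C)(C)C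
F3 | step 13 | (1S,2R,3R,4S)-1,4-diaryl-2,3-bis(tert-butyldimethylsilyloxymethyl)butane-1,4-diol | CC(C)(C)[Si](C)(C)OC[C@H]([C@H](O)c1cc(CC=C)c(OCc2ccc(O[Si](C(C)C)(C(C)C)C(C)C)c(OC)c2)c(OC)c1)[C@@H]([C@H](O)c1cc(Br)c(O[Si](C(C)C)(C(C)C)C(C)C)c(OC)c1)CO[Si](C)(C)C(C)(C)C
F4 | step 13 | (1S,2R,3R,4S)-configured single isomer of tetraol 18 | OC[C@H]([C@H](O)c1cc(CC=C)c(OCc2ccc(O[Si](C(C)C)(C(C)C)C(C)C)c(OC)c2)c(OC)c1)[C@@H]([C@H](O)c1cc(Br)c(O[Si](C(C)C)(C(C)C)C(C)C)c(OC)c1)CO
F5 | step 23 | bis(tert-butyldimethylsilyl) ether of triol 33 at both primary hydroxyls | COc1cc([C@H]2OC[C@H]3[C@@H]2CO[C@@H]3c2cc(OC)c3c(c2)[C@@H](CO[Si](C)(C)C(C)(C)C)[C@@H](c2ccc(O[Si](C(C)C)(C(C)C)C(C)C)c(OC)c2)O3)cc([C@@H](CO[Si](C)(C)C(C)(C)C)[C@@H](O)c2ccc(O[Si](C(C)C)(C(C)C)C(C)C)c(OC)c2)c1O[Si](C(C)C)(C(C)C)C(C)C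
F6 | step 23 | bis(tert-butyldimethylsilyl) ether of hydroxy ketone 34 at both primary hydroxyls | COc1cc([C@H]2OC[C@H]3[C@@H]2CO[C@@H]3c2cc(OC)c3c(c2)[C@@H](CO[Si](C)(C)C(C)(C)C)[C@@H](c2ccc(O[Si](C(C)C)(C(C)C)C(C)C)c(OC)c2)O3)cc([C@@H](CO[Si](C)(C)C(C)(C)C)C(=O)c2ccc(O[Si](C(C)C)(C(C)C)C(C)C)c(OC)c2)c1O[Si](C(C)C)(C(C)C)C(C)C
F7 | step 11 | (2R,3R)-triol dithiane: 16 with lactone and acetal reduced to two CH2OH groups, carbinol epimers | OC[C@H](C1(c2cc(CC=C)c(OCc3ccc(O[Si](C(C)C)(C(C)C)C(C)C)c(OC)c3)c(OC)c2)SCCCS1)[C@@H](C(O)c1cc(Br)c(O[Si](C(C)C)(C(C)C)C(C)C)c(OC)c1)CO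
F8 | step 11 | cyclic hemiketal (2-aryl-2-hydroxytetrahydrofuran) of the hydroxy ketone from F7, anomer and carbinol epimer mixture | OC[C@@H]1C(O)(c2cc(CC=C)c(OCc3ccc(O[Si](C(C)C)(C(C)C)C(C)C)c(OC)c3)c(OC)c2)OC[C@@H]1C(O)c1cc(Br)c(O[Si](C(C)C)(C(C)C)C(C)C)c(OC)c1
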